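**Retrosynthetic overview**

1. Labdane numbering is used (ring A: C1–C5 and C10; ring B: C5–C10; C20 on C10; C18/C19 on C4; C17 on C8; C11–C16 in the side chain). The plan rests on ring B: C8 carries the C17 formyl group next to C9 and the quaternary C10. This is the pattern of a cyclohexa-1,3-dienecarbaldehyde formed when the γ-carbon (C10) of one enal is joined to the β-carbon (C9) of a second and C8 closes onto C7.
2. Late stage: C8 is equilibrated and the C18/C19 diol unmasked last. C12–C13 is cut to a 9-vinyl decalin and 3-bromofuran-2(5H)-one (hydroboration, B-alkyl Suzuki–Miyaura). The vinyl group comes from the C9 ester, and the trans ring fusion from hydrogen-atom-transfer hydrogenation of the C5=C6–C7=C8 diene.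
3. Key disconnection: C9–C10 and C7–C8 (ring B) by an amine-catalysed dienamine–iminium [4+2] union of enal 9 with ethyl (E)-4-oxobut-2-enoate 10.
4. Enal 9 is cut at C5=C6 (ethynylation, Meyer–Schuster) to a spiro-acetonide cyclohexanone made from ethyl 2-oxocyclohexane-1-carboxylate (γ-methylation, hydroxymethylation, reduction).
5. Ring order: ring A is in the starting material, ring B is closed in step 8, the butenolide ring is bought and attached in step 15.

Key step: step 8

Assumption: the dienamine is taken to react through its cisoid C5–C6 rotamer on the face away from the C(Ph)2OSiMe3 group, so the (S)-amine, C[Si](C)(C)OC(c1ccccc1)(c1ccccc1)[C@@H]1CCCN1, is predicted to give (10S); if the sense of induction were the opposite, the (R)-amine would be used in the same way.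

**Route**

Step 1
Reactants: 1 ethyl 2-oxocyclohexane-1-carboxylate
Product: 2 ethyl 3-methyl-2-oxocyclohexane-1-carboxylate (racemic, keto/enol and diastereomer mixture)
Conditions: LiN(i-Pr)2 (2.2 equiv), THF, 0 °C; MeI (1.05 equiv), 0 °C; aq. NH4Cl
Reagents that add atoms: iodomethane, CI
Why: Dianion alkylation of a β-keto ester, in which the second deprotonation puts the more reactive carbanion on the γ-carbon (ring C3) and only that carbon is methylated; the new centre (later C10) is racemic and is erased in step 8.

Step 2
Reactants: 2 ethyl 3-methyl-2-oxocyclohexane-1-carboxylate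
Product: 3 ethyl 1-(hydroxymethyl)-3-methyl-2-oxocyclohexane-1-carboxylate (racemic, both diastereomers)
Conditions: 37% aq. HCHO, KHCO3 (cat.), THF, 23 °C
Reagents that add atoms: formaldehyde, C=O
Why: Base-catalysed aldol hydroxymethylation of the doubly activated α-carbon builds the quaternary carbon (later C4), and the mild bicarbonate does not enolise the ketone toward the methyl-bearing carbon.

Step 3
Reactants: 3 ethyl 1-(hydroxymethyl)-3-methyl-2-oxocyclohexane-1-carboxylate
Product: 4 2,2-bis(hydroxymethyl)-6-methylcyclohexan-1-ol (racemic, both diastereomers)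
Conditions: LiAlH4, THF, −20 → 23 °C; Fieser work-up
Reagents that add atoms: none
Why: Hydride reduction of ester and ketone, which at low temperature should outrun retro-aldol loss of formaldehyde; the carbinol configuration is irrelevant because it is oxidised in step 5.

Step 4
Reactants: 4 2,2-bis(hydroxymethyl)-6-methylcyclohexan-1-ol
Product: 5 3,3,8-trimethyl-2,4-dioxaspiro[5.5]undecan-7-ol (racemic, both diastereomers)
Conditions: Me2C(OMe)2, PPTS (cat.), CH2Cl2, 0 → 23 °C
Reagents that add atoms: 2,2-dimethoxypropane, COC(C)(C)OC
Why: Acid-catalysed transacetalisation under kinetic conditions, in which the two unhindered primary hydroxyls should close the spiro 1,3-dioxane faster than the secondary hydroxyl, flanked by the quaternary and the methyl-bearing carbons, is engaged.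

Step 5
Reactants: 5 3,3,8-trimethyl-2,4-dioxaspiro[5.5]undecan-7-ol
Product: 6 3,3,8-trimethyl-2,4-dioxaspiro[5.5]undecan-7-one (racemic)
Conditions: Dess–Martin periodinane, pyridine, CH2Cl2, 0 → 23 °C
Reagents that add atoms: none
Why: Dess–Martin oxidation of a hindered secondary alcohol under buffered conditions that leave the acetonide intact.

Step 6
Reactants: 6 3,3,8-trimethyl-2,4-dioxaspiro[5.5]undecan-7-one; 7 ethynylmagnesium bromide
Product: 8 7-ethynyl-3,3,8-trimethyl-2,4-dioxaspiro[5.5]undecan-7-ol (racemic, both diastereomers)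
Conditions: THF, 0 → 23 °C; aq. NH4Cl
Reagents that add atoms: none
Why: Grignard 1,2-addition, in which the small and weakly basic alkynyl nucleophile should add to the hindered ketone in preference to removing its single α-hydrogen; both carbinol diastereomers converge in step 7.

Step 7
Reactants: 8 7-ethynyl-3,3,8-trimethyl-2,4-dioxaspiro[5.5]undecan-7-ol
Product: 9 enal A, (E)-2-(3,3,8-trimethyl-2,4-dioxaspiro[5.5]undecan-7-ylidene)acetaldehyde (racemic at C10)
Conditions: VO(OSiPh3)3 (5 mol%), Ph3SiOH (cat.), xylene, 140 °C
Reagents that add atoms: none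
Why: Meyer–Schuster rearrangement through the propargyl vanadate and a [3,3] shift to the allenyl vanadate, which carries oxygen to the terminal carbon under non-acidic conditions that disfavour the Rupe dehydration and spare the acetonide; the E isomer (formyl away from the spiro carbon) is expected, and either geometry gives the same dienamine.

Step 8
Reactants: 9 enal A; 10 ethyl (E)-4-oxobut-2-enoate
Product: 13 dienal ester (9S,10S; ring B with C5=C6 and C7=C8; formyl on C8; ethyl ester on C9 cis to the C10 methyl; C4 spiro acetonide), via dienamine 11 (not isolated), via aminocyclohexene adduct 12 (not isolated)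
Conditions: (S)-2-[diphenyl(trimethylsilyloxy)methyl]pyrrolidine (20 mol%), PhCO2H (20 mol%), toluene, 23 → 40 °C
Reagents that add atoms: none
Why: Proposed new method: condensation of the amine with 9 and loss of the only γ-proton (C10–H; C4 is quaternary) gives dienamine 11, which erases the C10 centre and acts as a 1-amino diene; C10 bonds to C9, the β-carbon of the formyl-activated (free or iminium-bound) acrylate 10, the resulting C8 enol or enamine attacks the C7 iminium to give adduct 12, and the amine is expelled across C7–C8 (E1cB) to release dienal 13 and the catalyst. The closest known reaction type is the secondary-amine-catalysed dienamine–iminium formal [4+2] condensation of two enals to cyclohexa-1,3-dienecarbaldehydes, which has not been shown for a γ,γ-disubstituted dienamine that must create a quaternary carbon; thermal Diels–Alder reactions of 2,6,6-trisubstituted 1-vinylcyclohexenes, which form the same kind of quaternary centre, support its feasibility. Ring B closes either in one asynchronous [4+2] event or stepwise by a 6-(enolexo)-exo-trig Mannich attack of C8 on C7, and only the cisoid C5–C6 rotamer of the dienamine can close. C10 is controlled by the catalyst, whose C(Ph)2OSiMe3 group shields one face of the cisoid dienamine so that 10 adds to the open face (10S predicted with the (S)-amine), and C9 by the endo placement of the activating formyl or iminium group, which leaves the ester exo and therefore cis to the C10 methyl. The step needs cross- and not homo-coupling and γ- and not α-attack: 10 has no γ-hydrogen and cannot become a dienamine, the β,β-disubstituted 9 is a poor acceptor, and the formyl group outweighs the ester in directing attack to C9.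

Step 9
Reactants: 13 dienal ester
Product: 14 dienyl alcohol (9S,10S; as 13 with C8–CH2OH)
Conditions: NaBH4, CeCl3·7H2O, MeOH, −40 °C
Reagents that add atoms: none
Why: Luche reduction gives clean 1,2-reduction of the conjugated aldehyde while the ester and the C9 configuration are untouched under cold, non-basic conditions.

Step 10
Reactants: 14 dienyl alcohol
Product: 15 silyl ether (9S,10S; as 14 with C17–OSi(t-Bu)Me2)
Conditions: TBSCl, imidazole, CH2Cl2, 0 → 23 °C
Reagents that add atoms: tert-butyldimethylsilyl chloride, CC(C)(C)[Si](C)(C)Cl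
Why: Silylation of the primary allylic alcohol, which also blocks lactonisation of C17–OH onto the C9 ester.

Step 11
Reactants: 15 silyl ether
Product: 16 saturated ester (5S,9R,10R; trans-fused decalin; C8–CH2OTBS as both C8 epimers; C9–CO2Et cis to the C10 methyl)
Conditions: Mn(dpm)3 (10 mol%), PhSiH3, t-BuOOH, i-PrOH, 22 °C
Reagents that add atoms: none
Why: Metal-hydride hydrogen-atom-transfer (Mukaiyama-type) hydrogenation reduces the hindered diene stepwise through allylic and tertiary radicals, and the C5 radical should take its hydrogen on the face opposite the axial C10 methyl to give the more stable trans-fused decalin; C8 forms as a mixture that is equilibrated in step 18 and C9 is not touched.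

Step 12
Reactants: 16 saturated ester
Product: 17 primary alcohol (5S,9R,10R; C8 epimers; C9–CH2OH)
Conditions: LiAlH4, THF, 0 °C; Fieser work-up
Reagents that add atoms: none
Why: Hydride reduction of the ester to the C11 alcohol, to which the silyl ether and the acetonide are inert at 0 °C.

Step 13
Reactants: 17 primary alcohol
Product: 18 C9 aldehyde (5S,9R,10R; C8 epimers; C9–CHO)
Conditions: Dess–Martin periodinane, pyridine, CH2Cl2, 0 → 23 °C
Reagents that add atoms: none
Why: Dess–Martin oxidation under buffered, non-basic conditions, so that the C9 configuration is kept.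

Step 14
Reactants: 18 C9 aldehyde
Product: 19 9-vinyl decalin (5S,9R,10S; C8 epimers; C9–CH=CH2)
Conditions: Ph3PCH3Br, KN(SiMe3)2, THF, 0 °C; then 18, −78 → 0 °C
Reagents that add atoms: methyltriphenylphosphonium bromide, C[P+](c1ccccc1)(c1ccccc1)c1ccccc1.[Br-]
Why: Wittig methylenation, in which the unstabilised ylide should add to the aldehyde at low temperature faster than it removes the shielded C9 hydrogen.

Step 15
Reactants: 19 9-vinyl decalin; 20 3-bromofuran-2(5H)-one
Product: 22 butenolide silyl ether (5S,9R,10S; C8 epimers; C9–CH2CH2–butenolide), via B-alkyl-9-BBN borane 21 (not isolated)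
Conditions: 9-BBN, THF, 0 → 23 °C; then 20, PdCl2(dppf) (5 mol%), AsPh3, Cs2CO3, DMF/H2O, 23 °C
Reagents that add atoms: none
Why: Anti-Markovnikov hydroboration of the terminal alkene followed by B-alkyl Suzuki–Miyaura coupling with the α-bromo butenolide, whose activated C–Br bond adds readily to zerovalent palladium, under conditions used for α-halo enones at room temperature to spare the lactone.

Step 16
Reactants: 22 butenolide silyl ether
Product: 23 C17 alcohol (5S,9R,10S; C8 epimers)
Conditions: HF·pyridine, pyridine, THF, 0 → 23 °C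
Reagents that add atoms: none
Why: Fluoride-driven desilylation, in which buffered HF·pyridine cleaves the primary silyl ether and leaves the acetonide and the butenolide alone.

Step 17
Reactants: 23 C17 alcohol
Product: 24 C17 aldehyde acetonide (5S,9R,10S; C8 epimers)
Conditions: Dess–Martin periodinane, pyridine, CH2Cl2, 0 → 23 °C
Reagents that add atoms: none
Why: Dess–Martin oxidation of the primary alcohol to the aldehyde without over-oxidation and without base that could touch the butenolide.

Step 18
Reactants: 24 C17 aldehyde acetonide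
Product: 25 target, (5S,8S,9R,10S) in labdane numbering, (1R,2S,4aS,8aS)-5,5-bis(hydroxymethyl)-8a-methyl-1-[2-(2-oxo-2,5-dihydrofuran-3-yl)ethyl]decahydronaphthalene-2-carbaldehyde
Conditions: 2 M aq. HCl, THF, 40 °C
Reagents that add atoms: none
Why: Acid-catalysed acetal hydrolysis frees the C18/C19 diol while reversible enolisation of the C17 aldehyde should equilibrate C8 to the equatorial formyl group, trans to the C9 chain and free of the 1,3-diaxial clash with C20; the butenolide is stable to aqueous acid.

**Compound list**

1 | ethyl 2-oxocyclohexane-1-carboxylate | CCOC(=O)C1CCCCC1=O | starting material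
2 | ethyl 3-methyl-2-oxocyclohexane-1-carboxylate (racemic) | CCOC(=O)C1CCCC(C)C1=O | intermediate
3 | ethyl 1-(hydroxymethyl)-3-methyl-2-oxocyclohexane-1-carboxylate (racemic, both diastereomers) | CCOC(=O)C1(CO)CCCC(C)C1=O | intermediate
4 | 2,2-bis(hydroxymethyl)-6-methylcyclohexan-1-ol (racemic, both diastereomers) | CC1CCCC(CO)(CO)C1O | intermediate
5 | 3,3,8-trimethyl-2,4-dioxaspiro[5.5]undecan-7-ol (racemic, both diastereomers) | CC1CCCC2(COC(C)(C)OC2)C1O | intermediate
6 | 3,3,8-trimethyl-2,4-dioxaspiro[5.5]undecan-7-one (racemic) | CC1CCCC2(COC(C)(C)OC2)C1=O | intermediate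
7 | ethynylmagnesium bromide | C#C[Mg]Br | starting material
8 | 7-ethynyl-3,3,8-trimethyl-2,4-dioxaspiro[5.5]undecan-7-ol (racemic, both diastereomers) | CC1CCCC2(COC(C)(C)OC2)C1(O)C#C | intermediate
9 | enal A, (E)-2-(3,3,8-trimethyl-2,4-dioxaspiro[5.5]undecan-7-ylidene)acetaldehyde (racemic at C10) | O=C/C=C1\C(C)CCCC12COC(C)(C)OC2 | intermediate
10 | ethyl (E)-4-oxobut-2-enoate | CCOC(=O)/C=C/C=O | starting material
11 | dienamine N–C7=C6–C5=C10 from 9 and the (S)-amine (E enamine) | CC1=C(/C=C/N2CCC[C@H]2C(c2ccccc2)(c2ccccc2)O[Si](C)(C)C)C2(COC(C)(C)OC2)CCC1 | intermediate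
12 | aminocyclohexene adduct: C5=C6; pyrrolidine nitrogen on C7 trans to the C10 methyl; C8 formyl cis to the amine; C9 ester trans to the formyl and cis to the C10 methyl | C[C@@]12CCCC3(COC(C)(C)OC3)C1=C[C@H](N4CCC[C@H]4C(c4ccccc4)(c4ccccc4)O[Si](C)(C)C)[C@H](C=O)[C@H]2C(=O)OCC | intermediate
13 | dienal ester (9S,10S): C5=C6 and C7=C8, C8 formyl, C9 ethyl ester cis to C20, C4 spiro acetonide | C[C@@]12CCCC3(COC(C)(C)OC3)C1=CC=C(C=O)[C@H]2C(=O)OCC | intermediate
14 | dienyl alcohol (9S,10S): as 13 with C8–CH2OH | C[C@@]12CCCC3(COC(C)(C)OC3)C1=CC=C(CO)[C@H]2C(=O)OCC | intermediate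
15 | silyl ether (9S,10S): as 14 with C17–OTBS | C[C@@]12CCCC3(COC(C)(C)OC3)C1=CC=C(CO[Si](C)(C)C(C)(C)C)[C@H]2C(=O)OCC | intermediate
16 | saturated ester (5S,9R,10R; both C8 epimers): trans-decalin, C8–CH2OTBS, C9–CO2Et | C[C@@]12CCCC3(COC(C)(C)OC3)[C@H]1CCC(CO[Si](C)(C)C(C)(C)C)[C@H]2C(=O)OCC | intermediate
17 | primary alcohol (5S,9R,10R; both C8 epimers): C9–CH2OH | C[C@@]12CCCC3(COC(C)(C)OC3)[C@H]1CCC(CO[Si](C)(C)C(C)(C)C)[C@H]2CO | intermediate
18 | C9 aldehyde (5S,9R,10R; both C8 epimers) | C[C@@]12CCCC3(COC(C)(C)OC3)[C@H]1CCC(CO[Si](C)(C)C(C)(C)C)[C@H]2C=O | intermediate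
19 | 9-vinyl decalin (5S,9R,10S; both C8 epimers) | C[C@@]12CCCC3(COC(C)(C)OC3)[C@H]1CCC(CO[Si](C)(C)C(C)(C)C)[C@H]2C=C | intermediate
20 | 3-bromofuran-2(5H)-one | O=C1OCC=C1Br | starting material
21 | B-alkyl-9-BBN borane from 19 (boron on C12) | C[C@@]12CCCC3(COC(C)(C)OC3)[C@H]1CCC(CO[Si](C)(C)C(C)(C)C)[C@H]2CCB4C5CCCC4CCC5 | intermediate
22 | butenolide silyl ether (5S,9R,10S; both C8 epimers) | C[C@@]12CCCC3(COC(C)(C)OC3)[C@H]1CCC(CO[Si](C)(C)C(C)(C)C)[C@H]2CCC1=CCOC1=O | intermediate
23 | C17 alcohol (5S,9R,10S; both C8 epimers) | C[C@@]12CCCC3(COC(C)(C)OC3)[C@H]1CCC(CO)[C@H]2CCC1=CCOC1=O | intermediate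
24 | C17 aldehyde acetonide (5S,9R,10S; both C8 epimers) | C[C@@]12CCCC3(COC(C)(C)OC3)[C@H]1CCC(C=O)[C@H]2CCC1=CCOC1=O | intermediate
25 | target (5S,8S,9R,10S), CNP0332660.1 | C[C@@]12CCCC(CO)(CO)[C@H]1CC[C@H](C=O)[C@H]2CCC1=CCOC1=O | target

**Step count and risks**

Total step count: 18. Longest linear sequence: 18 steps (1 → 25); 7, 10 and 20 are bought.

Steps most likely to fail:

Step 8 (proposed new method). The dienamine may attack through its α-carbon C6 instead of C10, the quaternary centre may form with poor facial selectivity, or catalyst turnover may stall at the hindered adduct. The fallback makes the same two bonds by a Lewis-acid Diels–Alder reaction of a preformed 1-silyloxy diene, a known reaction type. It sets out from 9: soft enolisation (TBSOTf, Et3N, CH2Cl2, 0 °C) would give the tert-butyldimethylsilyl dienol ether F1. Cycloaddition of F1 with 10 under a triflimide-activated, proline-derived chiral oxazaborolidinium catalyst (CH2Cl2, −78 °C), in the enantiomeric form that adds to the same diene face, would give the endo 7-silyloxy cyclohexene aldehyde F2. Elimination of silanol (cat. p-TsOH, CH2Cl2, 0 °C) would come back to the route at 13.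

Step 7. The hindered tertiary carbinol may dehydrate toward C10 and rearrange to the methyl ketone (Rupe pathway), or the acetonide may be lost at 140 °C. The fallback adds the two carbons with a polarised alkyne and sets out from 6. Lithium ethoxyacetylide (ethoxyacetylene, n-BuLi, THF, −78 °C) would give the ethoxyalkynyl carbinol F3. Sc(OTf)3-catalysed Meyer–Schuster rearrangement (CH2Cl2/EtOH, 23 °C), which is reliable for adducts of hindered ketones, would give the unsaturated ethyl ester F4. Reduction with i-Bu2AlH (CH2Cl2, −78 °C) would give the allylic alcohol F5, and MnO2 (CH2Cl2) would come back to the route at 9.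

Step 15. The bromobutenolide may be enolised or opened by the aqueous base before it couples, or transmetalation of the alkylborane may be too slow. The fallback builds the butenolide by enolate alkylation and sulfoxide elimination and sets out from 19. Hydroboration–oxidation (9-BBN; NaOH, H2O2) would give the C12 alcohol F6, and PPh3/I2/imidazole the C12 iodide F7. Alkylation of the lithium enolate of 3-(phenylsulfanyl)oxolan-2-one with F7 (LiN(SiMe3)2, THF/HMPA, −78 → 0 °C) would give the sulfide lactone F8, and mCPBA (CH2Cl2, −78 °C) the sulfoxide F9. Thermolysis (toluene, 110 °C, CaCO3) would eliminate benzenesulfenic acid toward the ring and come back to the route at 22.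

**Further compounds**

F1 | step 8 | tert-butyldimethylsilyl dienol ether of 9 (E, silyloxy on C7) | CC1=C(/C=C/O[Si](C)(C)C(C)(C)C)C2(COC(C)(C)OC2)CCC1
F2 | step 8 | 7-silyloxy cyclohexene aldehyde (endo adduct; C7–OTBS cis to C8 formyl; C9 ester cis to C20) | C[C@@]12CCCC3(COC(C)(C)OC3)C1=C[C@H](O[Si](C)(C)C(C)(C)C)[C@H](C=O)[C@H]2C(=O)OCC
F3 | step 7 | 7-(ethoxyethynyl)-3,3,8-trimethyl-2,4-dioxaspiro[5.5]undecan-7-ol | CCOC#CC1(O)C(C)CCCC12COC(C)(C)OC2
F4 | step 7 | ethyl (E)-2-(3,3,8-trimethyl-2,4-dioxaspiro[5.5]undecan-7-ylidene)acetate | CCOC(=O)/C=C1\C(C)CCCC12COC(C)(C)OC2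
F5 | step 7 | (E)-2-(3,3,8-trimethyl-2,4-dioxaspiro[5.5]undecan-7-ylidene)ethan-1-ol | OC/C=C1\C(C)CCCC12COC(C)(C)OC2
F6 | step 15 | C12 alcohol (C9–CH2CH2OH; both C8 epimers) | C[C@@]12CCCC3(COC(C)(C)OC3)[C@H]1CCC(CO[Si](C)(C)C(C)(C)C)[C@H]2CCO
F7 | step 15 | C12 iodide (C9–CH2CH2I; both C8 epimers) | C[C@@]12CCCC3(COC(C)(C)OC3)[C@H]1CCC(CO[Si](C)(C)C(C)(C)C)[C@H]2CCI
F8 | step 15 | sulfide lactone (3-alkyl-3-(phenylsulfanyl)oxolan-2-one; both C8 and C13 epimers) | C[C@@]12CCCC3(COC(C)(C)OC3)[C@H]1CCC(CO[Si](C)(C)C(C)(C)C)[C@H]2CCC1(Sc3ccccc3)CCOC1=O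
F9 | step 15 | sulfoxide lactone (3-alkyl-3-(phenylsulfinyl)oxolan-2-one; epimer mixture) | C[C@@]12CCCC3(COC(C)(C)OC3)[C@H]1CCC(CO[Si](C)(C)C(C)(C)C)[C@H]2CCC1(S(=O)c3ccccc3)CCOC1=O
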